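TBS = tert‑butyldimethylsilyl throughout. Flavan numbering is used for the target: O1, C2, C3, C4, C4a, C5–C8, C8a (rings A and C), ring B = 4‑hydroxyphenyl on C2, ring D = the resorcinol ring of the stilbene on C4, ring E = its catechol ring.

## Analysis of the target

- Target 18 is a 4‑arylflavan‑3‑ol. The chroman core (benzo ring A with only a 7‑OH, heterocycle C = O1–C2–C3–C4–C4a–C8a) carries ring B on C2 and a hydroxyl on C3. C4 is bound to C2 of the resorcinol ring of a piceatannol unit, ortho to a phenolic OH and ortho to the (E)‑styryl arm.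
- The three contiguous stereocentres are C2 (R), C3 (S) and C4 (S). The 2‑aryl and 4‑aryl groups are cis and the 3‑OH is trans to both, so all three substituents are equatorial on the half‑chair of ring C. C2 is a benzylic ether that can be corrected by equilibration; C3 and C4 cannot.
- C4 is a doubly benzylic methine between two ortho‑oxygenated rings, and ring D is substituted at both positions ortho to it. The C4–ring D bond is the most crowded bond of the molecule, and no functional group directs the configuration at C4.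
- Sensitive groups: six free phenols including a catechol (air oxidation in base), the stilbene (ruled out: hydrogenolysis, hydroboration, epoxidation, dihydroxylation; it also captures benzylic cations), and the C2–O1 benzylic ether activated by the 4′‑oxygen.
- What makes it hard: absolute control at C4, joining the stilbene through the right carbon, and a protecting‑group scheme that needs neither hydrogenolysis nor strong Lewis acid at the end.
- The feature that invites the chosen move: O1–C8a–C4a–C4 is the retron of an ortho‑quinone methide of ring A. C2–C3, with the 4‑oxygenated aryl on C2 and oxygen on C3, is an (E)‑β‑oxygenated 4‑oxystyrene. Ring C and its three stereocentres are therefore one oxa‑[4+2] adduct.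

## Retrosynthetic reasoning

**18 from 17.** Only the six phenolic silyl ethers are removed. Silyl protection is chosen because its removal needs no hydrogenolysis (stilbene) and no strong Lewis acid (ring C), and because aryl silyl ethers survive the acid of the key step.

**17 from 13 and 16.** The aryl–vinyl bond of the styryl arm is cut (Mizoroki–Heck). The stilbene is introduced late on purpose: a styryl group ortho to the benzhydryl carbon would capture the cationic intermediate of the key step in a cation–olefin cyclisation to an indane, and would compete as a 2π partner. A bromine on ring D holds its place. The bromine also means both ortho positions of ring D are substituted, which shuts off Friedel–Crafts side reactions on that ring.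

**13 from 12, and 12 from 7 and 10 through 11.** This is the key disconnection. Both bonds that ring C makes to its stereocentres, C4–C3 and O1–C2, are cut at once. This leads back to quinone methide 11, which is generated from the racemic benzhydrol 7, and to the (E)‑enol acetate 10. The forward reaction must form two bonds, close ring C and set C2, C3 and C4 in one catalytic asymmetric operation. The cut is made here and not at C4–ring D because it moves the crowded C4–ring D bond back to a carbonyl addition, and places all the stereochemistry in one step with a planar, achiral precursor. The acetate on O3 is then removed reductively to give 13.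

**7 from 2 and 6, with 6 from 5, 5 from 4, 4 from 3.** C4 is the former formyl carbon of salicylaldehyde 2. The C4–ring D bond is made by addition of aryl Grignard 6, so no stereocontrol is needed. The free ortho‑phenol of 2 becomes the only free phenol of 7, so only ring A can form the quinone methide. The iodine of 5 marks the carbon that becomes attached to C4 and is exchanged selectively next to the bromine.

**10 from 9, and 9 from 8.** The (E)‑geometry that becomes the C2/C3 trans relationship is fixed by a Wittig reaction with a stabilised ylide. The enol oxygen is then inserted by Baeyer–Villiger oxidation with retention of geometry.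

**16 from 15, 15 from 14; 2 from 1.** Routine silylation and methylenation deliver the Heck partner and the salicylaldehyde.

## Alternatives that were turned down

**Alternative 1:** the textbook, biomimetic cut of the C4–ring D bond.
- Forward key step: acid ionisation of (2R,3S,4R)‑flavan‑3,4‑diol A1 to the C4 benzylic cation and Friedel–Crafts capture by piceatannol A2, giving 18 directly.
- Turned down because A2 offers several nucleophilic sites (C2/C6 and C4 of the resorcinol ring, the styrene β‑carbon, the catechol ring), and 18 remains a nucleophile that can be alkylated again.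
- The 5‑deoxy ring A gives a poorly stabilised, unselective cation, which also attacks C6/C8 of a second molecule of A1.
- C4 is left to substrate bias, and the stilbene sits in the acid with a cation.
- A1 is not a commercial enantiopure compound. Its C2/C3 stereocentres need their own asymmetric synthesis of five or more steps, so none of the stereochemical work is saved.

**Alternative 2:** dearomatisation of a flavylium ion.
- Forward: a 2,6‑disubstituted ring D aryl‑metal adds to flavone A3 and dehydration gives the 4‑arylflavylium salt A4. Enantioselective hydride transfer to C4 (chiral phosphate, dihydropyridine donor) gives flav‑2‑ene A5. Anti hydroboration–oxidation then relays C4 to C3 and C2.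
- Turned down because it still makes the crowded C4–ring D bond by aryl addition, now to a vinylogous ester with a di‑ortho‑substituted nucleophile.
- In A4 the perpendicular ring D puts one ortho substituent over each face of C4, so face discrimination by the hydride donor is doubtful.
- The strongly acidic flavylium stage calls for methyl‑type ethers, whose Lewis‑acid removal the flavan‑3‑ol does not tolerate.
- The stereocentres are set in two separate operations, and the route is longer.

**Alternative 3:** cut of the C4–C4a bond.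
- Forward: Lewis‑acid‑promoted 6‑endo epoxy‑arene cyclisation of aryl ether A6. Ring A attacks the benzylic epoxide carbon with inversion and leaves the 3,4‑trans alcohol.
- Turned down because A6 already contains all three stereocentres, so the key step simplifies nothing.
- The 4‑oxybenzylic C2–O bond of A6 ionises under the same Lewis acid.
- Ring A can attack through two ortho sites (5‑ versus 7‑oxygenated chroman).
- The ortho‑bromine weakens the benzylic activation needed for 6‑endo over 5‑exo opening.

Key step: step 7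

Assumption: the sense of induction of the chiral acid in step 7 cannot be derived from first principles for this new substrate pair; the catalyst is defined as the enantiomer that favours 12.

## Route

Step 1
Reactants: 1 2,4‑dihydroxybenzaldehyde
Product: 2 4‑(tert‑butyldimethylsilyloxy)‑2‑hydroxybenzaldehyde
Conditions: TBSCl (1.05 equiv), imidazole, CH2Cl2, 0 °C
Reagents that add atoms: tert‑butyldimethylsilyl chloride, CC(C)(C)[Si](C)(C)Cl
Why: Selective O‑silylation; the 2‑OH is hydrogen‑bonded to the formyl group and much less nucleophilic, so only the 4‑OH should react.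

Step 2
Reactants: 3 5‑bromobenzene‑1,3‑diol
Product: 4 1‑bromo‑3,5‑bis(tert‑butyldimethylsilyloxy)benzene
Conditions: TBSCl (2.3 equiv), imidazole, DMF, rt
Reagents that add atoms: tert‑butyldimethylsilyl chloride, CC(C)(C)[Si](C)(C)Cl
Why: Standard exhaustive silylation of both phenols.

Step 3
Reactants: 4 1‑bromo‑3,5‑bis(tert‑butyldimethylsilyloxy)benzene
Product: 5 1‑bromo‑2‑iodo‑3,5‑bis(tert‑butyldimethylsilyloxy)benzene
Conditions: NIS (1.05 equiv), TFA (10 mol %), MeCN, 0 °C to rt
Reagents that add atoms: N‑iodosuccinimide, O=C1CCC(=O)N1I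
Why: Electrophilic aromatic iodination; C2 is para to one silyloxy group and ortho to the other, whereas the only other activated site lies between two bulky silyloxy groups.

Step 4
Reactants: 5 1‑bromo‑2‑iodo‑3,5‑bis(tert‑butyldimethylsilyloxy)benzene; 2 4‑(tert‑butyldimethylsilyloxy)‑2‑hydroxybenzaldehyde
Product: 7 [2‑bromo‑4,6‑bis(tert‑butyldimethylsilyloxy)phenyl][4‑(tert‑butyldimethylsilyloxy)‑2‑hydroxyphenyl]methanol (racemic), via aryl Grignard reagent 6 (not isolated)
Conditions: 5 (2.1 equiv), iPrMgCl·LiCl (2.1 equiv), THF, −40 °C; then 2 (1.0 equiv), −40 to −10 °C; aq. NH4Cl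
Reagents that add atoms: isopropylmagnesium chloride–lithium chloride complex, CC(C)[Mg]Cl.[Li+].[Cl-] (supplies the MgCl of intermediate 6 only)
Why: Chemoselective iodine–magnesium exchange (iodide far faster than bromide, carbanion stabilised by the flanking Br and O) followed by Grignard addition; the first equivalent of 6 deprotonates the phenol and the magnesium chelate activates the formyl group. The new carbinol centre needs no control because it becomes planar in step 7.

Step 5
Reactants: 8 4‑(tert‑butyldimethylsilyloxy)benzaldehyde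
Product: 9 (E)‑4‑[4‑(tert‑butyldimethylsilyloxy)phenyl]but‑3‑en‑2‑one
Conditions: Ph3P=CHC(O)CH3 (1.2 equiv), toluene, 90 °C
Reagents that add atoms: 1‑(triphenyl‑λ5‑phosphanylidene)propan‑2‑one, CC(=O)C=P(c1ccccc1)(c1ccccc1)c1ccccc1
Why: Wittig olefination with a stabilised ylide, which should give the (E)‑enone.

Step 6
Reactants: 9 (E)‑4‑[4‑(tert‑butyldimethylsilyloxy)phenyl]but‑3‑en‑2‑one
Product: 10 (E)‑2‑[4‑(tert‑butyldimethylsilyloxy)phenyl]ethenyl acetate
Conditions: (BnSe)2 (5 mol %), 30 % aq. H2O2 (2 equiv), MeCN, rt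
Reagents that add atoms: hydrogen peroxide, OO
Why: Baeyer–Villiger oxidation of an (E)‑α,β‑unsaturated methyl ketone under organoselenium catalysis; the electron‑rich styryl group should migrate in preference to methyl with retention of the (E)‑geometry, giving the enol acetate.

Step 7
Reactants: 7 [2‑bromo‑4,6‑bis(tert‑butyldimethylsilyloxy)phenyl][4‑(tert‑butyldimethylsilyloxy)‑2‑hydroxyphenyl]methanol; 10 (E)‑2‑[4‑(tert‑butyldimethylsilyloxy)phenyl]ethenyl acetate
Product: 12 (2R,3S,4S)‑4‑[2‑bromo‑4,6‑bis(tert‑butyldimethylsilyloxy)phenyl]‑7‑(tert‑butyldimethylsilyloxy)‑2‑[4‑(tert‑butyldimethylsilyloxy)phenyl]chroman‑3‑yl acetate, via ortho‑quinone methide 11 (not isolated)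
Conditions: 3,3′‑bis(2,4,6‑triisopropylphenyl)‑BINOL N‑triflylphosphoramide (10 mol %, enantiomer giving the (2R,3S,4S) product), 10 (2.0 equiv), 5 Å MS, toluene, −20 °C to rt
Reagents that add atoms: none
Why: Proposed new method: the chiral N‑triflylphosphoramide dehydrates 7 to the hydrogen‑bonded (E)‑ortho‑quinone methide 11, which should add enol acetate 10 in an inverse‑electron‑demand oxa‑[4+2] cycloaddition (hetero‑Diels–Alder); the closest known reactions are the chiral Brønsted‑acid‑catalysed [4+2] cycloadditions of benzhydrol‑derived ortho‑quinone methides with styrenes and their cycloadditions with (E)‑β‑alkyl‑4‑alkoxystyrenes, and the new element is the β‑acyloxy group on the styrene. Ring C closes in the [4+2] mode: the acetoxy‑bearing carbon of 10 (C3) bonds to the electrophilic methide carbon C4 and O1 bonds to C2; if the process is stepwise, the second bond forms by 6‑exo‑trig capture of the quinone‑methide‑like C2 cation by the phenolic oxygen. Regiochemistry is secured by the 4‑silyloxyphenyl group, which makes the acetoxy‑bearing carbon the nucleophilic terminus and C2 the cation‑stabilised one, while the ester oxygen is a weak donor because its lone pair is engaged by the carbonyl group. The C2/C3 trans relationship follows from the (E)‑geometry of 10 (suprafacial addition); in a stepwise course, acetoxy participation and acid equilibration of the benzylic ether C2 lead to the same all‑equatorial isomer. The C3/C4 trans and C2/C4 cis relationships follow from the aryl‑endo transition state on the (E)‑methide. The absolute configuration at C4, and through the transition‑state topology at C3 and C2, is set by the chiral counter‑anion, which shields one face of 11. The step needs regio‑, endo‑ and enantioface selectivity and chemoselectivity over acetyl transfer from 10; the doubly ortho‑substituted ring D blocks Friedel–Crafts closure to an indane, and the aryl silyl ethers tolerate the acid.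

Step 8
Reactants: 12 (2R,3S,4S)‑4‑[2‑bromo‑4,6‑bis(tert‑butyldimethylsilyloxy)phenyl]‑7‑(tert‑butyldimethylsilyloxy)‑2‑[4‑(tert‑butyldimethylsilyloxy)phenyl]chroman‑3‑yl acetate
Product: 13 (2R,3S,4S)‑4‑[2‑bromo‑4,6‑bis(tert‑butyldimethylsilyloxy)phenyl]‑7‑(tert‑butyldimethylsilyloxy)‑2‑[4‑(tert‑butyldimethylsilyloxy)phenyl]chroman‑3‑ol
Conditions: DIBAL‑H (2.5 equiv), CH2Cl2, −78 °C; Rochelle salt
Reagents that add atoms: none
Why: Reductive cleavage of the acetate at low temperature; no basic methanolysis is used, so the aryl silyl ethers, the aryl bromide and the stereocentres should stay untouched.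

Step 9
Reactants: 14 3,4‑dihydroxybenzaldehyde
Product: 15 3,4‑bis(tert‑butyldimethylsilyloxy)benzaldehyde
Conditions: TBSCl (2.3 equiv), imidazole, DMF, rt
Reagents that add atoms: tert‑butyldimethylsilyl chloride, CC(C)(C)[Si](C)(C)Cl
Why: Standard silylation of the catechol.

Step 10
Reactants: 15 3,4‑bis(tert‑butyldimethylsilyloxy)benzaldehyde
Product: 16 3,4‑bis(tert‑butyldimethylsilyloxy)styrene
Conditions: Ph3PCH3Br (1.3 equiv), NaHMDS (1.25 equiv), THF, 0 °C to rt
Reagents that add atoms: methyltriphenylphosphonium bromide, C[P+](c1ccccc1)(c1ccccc1)c1ccccc1.[Br-]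
Why: Wittig methylenation; the ylide is preformed with a non‑nucleophilic amide base so that the aryl silyl ethers are not attacked.

Step 11
Reactants: 13 (2R,3S,4S)‑4‑[2‑bromo‑4,6‑bis(tert‑butyldimethylsilyloxy)phenyl]‑7‑(tert‑butyldimethylsilyloxy)‑2‑[4‑(tert‑butyldimethylsilyloxy)phenyl]chroman‑3‑ol; 16 3,4‑bis(tert‑butyldimethylsilyloxy)styrene
Product: 17 (2R,3S,4S)‑4‑{2,4‑bis(tert‑butyldimethylsilyloxy)‑6‑[(E)‑2‑[3,4‑bis(tert‑butyldimethylsilyloxy)phenyl]ethenyl]phenyl}‑7‑(tert‑butyldimethylsilyloxy)‑2‑[4‑(tert‑butyldimethylsilyloxy)phenyl]chroman‑3‑ol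
Conditions: Pd2(dba)3 (2.5 mol %), [(t‑Bu)3PH]BF4 (10 mol %), Cy2NMe (1.5 equiv), 16 (1.5 equiv), 1,4‑dioxane, 90 °C
Reagents that add atoms: none
Why: Mizoroki–Heck reaction with a bulky electron‑rich phosphine, the catalyst type suited to electron‑rich ortho‑substituted aryl bromides; syn‑carbopalladation and syn‑β‑hydride elimination should give the (E)‑stilbene. The stilbene is introduced only now because it would not survive the cationic conditions of step 7.

Step 12
Reactants: 17 (2R,3S,4S)‑4‑{2,4‑bis(tert‑butyldimethylsilyloxy)‑6‑[(E)‑2‑[3,4‑bis(tert‑butyldimethylsilyloxy)phenyl]ethenyl]phenyl}‑7‑(tert‑butyldimethylsilyloxy)‑2‑[4‑(tert‑butyldimethylsilyloxy)phenyl]chroman‑3‑ol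
Product: 18 (2R,3S,4S)‑4‑{2‑[(E)‑2‑(3,4‑dihydroxyphenyl)ethenyl]‑4,6‑dihydroxyphenyl}‑2‑(4‑hydroxyphenyl)chroman‑3,7‑diol
Conditions: TBAF (7 equiv), AcOH (7 equiv), THF, 0 °C to rt, argon
Reagents that add atoms: none
Why: Fluoride desilylation of the six aryl silyl ethers, buffered with acetic acid so that free phenoxides (catechol oxidation, ring opening at C2 through the ring B quinone methide) do not build up.

## Compound list

1 | 2,4‑dihydroxybenzaldehyde | O=Cc1ccc(O)cc1O | starting material
2 | 4‑(tert‑butyldimethylsilyloxy)‑2‑hydroxybenzaldehyde | O=Cc1ccc(O[Si](C)(C)C(C)(C)C)cc1O | intermediate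
3 | 5‑bromobenzene‑1,3‑diol | Oc1cc(O)cc(Br)c1 | starting material
4 | 1‑bromo‑3,5‑bis(tert‑butyldimethylsilyloxy)benzene | CC(C)(C)[Si](C)(C)Oc1cc(Br)cc(O[Si](C)(C)C(C)(C)C)c1 | intermediate
5 | 1‑bromo‑2‑iodo‑3,5‑bis(tert‑butyldimethylsilyloxy)benzene | CC(C)(C)[Si](C)(C)Oc1cc(O[Si](C)(C)C(C)(C)C)c(I)c(Br)c1 | intermediate
6 | [2‑bromo‑4,6‑bis(tert‑butyldimethylsilyloxy)phenyl]magnesium chloride | CC(C)(C)[Si](C)(C)Oc1cc(O[Si](C)(C)C(C)(C)C)c([Mg]Cl)c(Br)c1 | intermediate (not isolated)
7 | [2‑bromo‑4,6‑bis(tert‑butyldimethylsilyloxy)phenyl][4‑(tert‑butyldimethylsilyloxy)‑2‑hydroxyphenyl]methanol (racemic) | OC(c1ccc(O[Si](C)(C)C(C)(C)C)cc1O)c1c(O[Si](C)(C)C(C)(C)C)cc(O[Si](C)(C)C(C)(C)C)cc1Br | intermediate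
8 | 4‑(tert‑butyldimethylsilyloxy)benzaldehyde | O=Cc1ccc(O[Si](C)(C)C(C)(C)C)cc1 | starting material
9 | (E)‑4‑[4‑(tert‑butyldimethylsilyloxy)phenyl]but‑3‑en‑2‑one | CC(=O)/C=C/c1ccc(O[Si](C)(C)C(C)(C)C)cc1 | intermediate
10 | (E)‑2‑[4‑(tert‑butyldimethylsilyloxy)phenyl]ethenyl acetate | CC(=O)O/C=C/c1ccc(O[Si](C)(C)C(C)(C)C)cc1 | intermediate
11 | (6E)‑6‑{[2‑bromo‑4,6‑bis(tert‑butyldimethylsilyloxy)phenyl]methylidene}‑3‑(tert‑butyldimethylsilyloxy)cyclohexa‑2,4‑dien‑1‑one | O=C1C=C(O[Si](C)(C)C(C)(C)C)C=C/C1=C\c1c(O[Si](C)(C)C(C)(C)C)cc(O[Si](C)(C)C(C)(C)C)cc1Br | intermediate (not isolated)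
12 | (2R,3S,4S)‑4‑[2‑bromo‑4,6‑bis(tert‑butyldimethylsilyloxy)phenyl]‑7‑(tert‑butyldimethylsilyloxy)‑2‑[4‑(tert‑butyldimethylsilyloxy)phenyl]chroman‑3‑yl acetate | CC(C)(C)[Si](C)(C)Oc1ccc([C@H]2Oc3cc(O[Si](C)(C)C(C)(C)C)ccc3[C@@H](c3c(O[Si](C)(C)C(C)(C)C)cc(O[Si](C)(C)C(C)(C)C)cc3Br)[C@@H]2OC(C)=O)cc1 | intermediate
13 | (2R,3S,4S)‑4‑[2‑bromo‑4,6‑bis(tert‑butyldimethylsilyloxy)phenyl]‑7‑(tert‑butyldimethylsilyloxy)‑2‑[4‑(tert‑butyldimethylsilyloxy)phenyl]chroman‑3‑ol | CC(C)(C)[Si](C)(C)Oc1ccc([C@H]2Oc3cc(O[Si](C)(C)C(C)(C)C)ccc3[C@@H](c3c(O[Si](C)(C)C(C)(C)C)cc(O[Si](C)(C)C(C)(C)C)cc3Br)[C@@H]2O)cc1 | intermediate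
14 | 3,4‑dihydroxybenzaldehyde | O=Cc1ccc(O)c(O)c1 | starting material
15 | 3,4‑bis(tert‑butyldimethylsilyloxy)benzaldehyde | O=Cc1ccc(O[Si](C)(C)C(C)(C)C)c(O[Si](C)(C)C(C)(C)C)c1 | intermediate
16 | 3,4‑bis(tert‑butyldimethylsilyloxy)styrene | C=Cc1ccc(O[Si](C)(C)C(C)(C)C)c(O[Si](C)(C)C(C)(C)C)c1 | intermediate
17 | (2R,3S,4S)‑4‑{2,4‑bis(tert‑butyldimethylsilyloxy)‑6‑[(E)‑2‑[3,4‑bis(tert‑butyldimethylsilyloxy)phenyl]ethenyl]phenyl}‑7‑(tert‑butyldimethylsilyloxy)‑2‑[4‑(tert‑butyldimethylsilyloxy)phenyl]chroman‑3‑ol | CC(C)(C)[Si](C)(C)Oc1ccc([C@H]2Oc3cc(O[Si](C)(C)C(C)(C)C)ccc3[C@@H](c3c(O[Si](C)(C)C(C)(C)C)cc(O[Si](C)(C)C(C)(C)C)cc3/C=C/c3ccc(O[Si](C)(C)C(C)(C)C)c(O[Si](C)(C)C(C)(C)C)c3)[C@@H]2O)cc1 | intermediate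
18 | (2R,3S,4S)‑4‑{2‑[(E)‑2‑(3,4‑dihydroxyphenyl)ethenyl]‑4,6‑dihydroxyphenyl}‑2‑(4‑hydroxyphenyl)chroman‑3,7‑diol | Oc1ccc([C@H]2Oc3cc(O)ccc3[C@@H](c3c(O)cc(O)cc3/C=C/c3ccc(O)c(O)c3)[C@@H]2O)cc1 | target

## Step count and least certain steps

Total step count: 12. Longest linear sequence: 7 steps (3 → 4 → 5 → 7 → 12 → 13 → 17 → 18; steps 2, 3, 4, 7, 8, 11, 12).

**Step 7 (key step, proposed new method).**
- What may go wrong: reversal of regiochemistry (ester‑oxygen‑controlled addition placing the aryl group on C3); acetyl transfer from the enol ester to the phenol or carbinol; slow addition at the crowded methide carbon with oligomerisation of the quinone methide; exo approach giving the 3,4‑cis series; poor face selectivity.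
- Fallback with known chemistry, setting out from 7 and returning at 13:
  - Benzhydrol 7 is heated in toluene over molecular sieves with diethyl (E)‑{2‑[4‑(tert‑butyldimethylsilyloxy)phenyl]ethenyl}boronate F1 and catalytic 3,3′‑dibromo‑BINOL (antipode chosen for the S product). F1 is made in one pot from commercial tert‑butyl(4‑ethynylphenoxy)dimethylsilane by hydroboration with diisopinocampheylborane and treatment with acetaldehyde.
  - The chiral‑biphenol‑catalysed 1,4‑addition of the alkenyl group to quinone methide 11 should form the C3–C4 bond and set C4. It gives 2‑{(1S,2E)‑1‑[2‑bromo‑4,6‑bis(tert‑butyldimethylsilyloxy)phenyl]‑3‑[4‑(tert‑butyldimethylsilyloxy)phenyl]prop‑2‑en‑1‑yl}‑5‑(tert‑butyldimethylsilyloxy)phenol F2.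
  - Shi epoxidation of F2 (Oxone, buffered MeCN/dimethoxymethane/water, 0 °C) uses the ketone enantiomer that delivers the (2S,3S)‑epoxide; by the spiro transition‑state model this is the antipode of the fructose‑derived ketone. It gives, under reagent control, 2‑{(S)‑[2‑bromo‑4,6‑bis(tert‑butyldimethylsilyloxy)phenyl]{(2S,3S)‑3‑[4‑(tert‑butyldimethylsilyloxy)phenyl]oxiran‑2‑yl}methyl}‑5‑(tert‑butyldimethylsilyloxy)phenol F3.
  - F3 is not isolated. With catalytic PPTS the phenol should open it 6‑endo at the 4‑silyloxybenzylic carbon with inversion, giving the 2,3‑trans alcohol 13.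

**Step 6.**
- What may go wrong: over‑oxidation of the electron‑rich enol acetate (epoxidation and rearrangement), or epoxidation of the enone in competition with oxygen insertion.
- Fallback, setting out from 8 and returning at 10:
  - Aldehyde 8 is homologated by Wittig reaction with methoxymethylenetriphenylphosphorane to tert‑butyl[4‑(2‑methoxyethenyl)phenoxy]dimethylsilane F4 (E/Z mixture).
  - Mild aqueous acid hydrolysis of F4 gives [4‑(tert‑butyldimethylsilyloxy)phenyl]acetaldehyde F5.
  - Enol acetylation of F5 (Ac2O, KOAc) gives 10 as an E/Z mixture, from which the (E)‑isomer is separated by chromatography.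

**Step 4.**
- What may go wrong: aryne formation from the ortho‑bromoaryl Grignard reagent on warming; migration of the ortho silyl group to the new alkoxide; sluggish addition of the doubly ortho‑substituted nucleophile to the magnesium phenoxide aldehyde.
- Fallback with reversed polarity, setting out from 5 (through 6) and returning at 7:
  - Grignard reagent 6 is quenched with DMF to give 2‑bromo‑4,6‑bis(tert‑butyldimethylsilyloxy)benzaldehyde F6.
  - The bromomagnesium phenoxide of commercial 3‑(tert‑butyldimethylsilyloxy)phenol (EtMgBr, toluene/CH2Cl2) is added to F6. Chelation‑controlled ortho‑hydroxyalkylation, at the ortho position para to the silyloxy group, should give 7.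

**Step 11.**
- What may go wrong: slow oxidative addition and carbopalladation at the hindered bromide, with protodebromination or catalyst death.
- Fallback, setting out from 13 and 15 and returning at 17:
  - Aldehyde 15 is converted by boron‑Wittig olefination (bis(pinacolatoboryl)methane, LiTMP, THF, −78 °C to rt) into 2‑{(E)‑2‑[3,4‑bis(tert‑butyldimethylsilyloxy)phenyl]ethenyl}‑4,4,5,5‑tetramethyl‑1,3,2‑dioxaborolane F7.
  - Suzuki–Miyaura coupling of F7 with 13 (Pd(OAc)2, SPhos, K3PO4, toluene/water, 80 °C) replaces the carbopalladation by a transmetalation and gives 17 with retention of the (E)‑geometry. Partial loss of silyl groups here is harmless because step 12 removes them all.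

## Further compounds

F1 | step 7 | diethyl (E)‑{2‑[4‑(tert‑butyldimethylsilyloxy)phenyl]ethenyl}boronate | CCOB(OCC)/C=C/c1ccc(O[Si](C)(C)C(C)(C)C)cc1
F2 | step 7 | 2‑{(1S,2E)‑1‑[2‑bromo‑4,6‑bis(tert‑butyldimethylsilyloxy)phenyl]‑3‑[4‑(tert‑butyldimethylsilyloxy)phenyl]prop‑2‑en‑1‑yl}‑5‑(tert‑butyldimethylsilyloxy)phenol | Oc1cc(O[Si](C)(C)C(C)(C)C)ccc1[C@@H](c1c(O[Si](C)(C)C(C)(C)C)cc(O[Si](C)(C)C(C)(C)C)cc1Br)/C=C/c1ccc(O[Si](C)(C)C(C)(C)C)cc1
F3 | step 7 | 2‑{(S)‑[2‑bromo‑4,6‑bis(tert‑butyldimethylsilyloxy)phenyl]{(2S,3S)‑3‑[4‑(tert‑butyldimethylsilyloxy)phenyl]oxiran‑2‑yl}methyl}‑5‑(tert‑butyldimethylsilyloxy)phenol | CC(C)(C)[Si](C)(C)Oc1ccc(cc1)[C@@H]1O[C@H]1[C@H](c1c(O[Si](C)(C)C(C)(C)C)cc(O[Si](C)(C)C(C)(C)C)cc1Br)c1ccc(O[Si](C)(C)C(C)(C)C)cc1O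
F4 | step 6 | tert‑butyl[4‑(2‑methoxyethenyl)phenoxy]dimethylsilane (E/Z mixture) | COC=Cc1ccc(O[Si](C)(C)C(C)(C)C)cc1
F5 | step 6 | [4‑(tert‑butyldimethylsilyloxy)phenyl]acetaldehyde | O=CCc1ccc(O[Si](C)(C)C(C)(C)C)cc1
F6 | step 4 | 2‑bromo‑4,6‑bis(tert‑butyldimethylsilyloxy)benzaldehyde | O=Cc1c(Br)cc(O[Si](C)(C)C(C)(C)C)cc1O[Si](C)(C)C(C)(C)C
F7 | step 11 | 2‑{(E)‑2‑[3,4‑bis(tert‑butyldimethylsilyloxy)phenyl]ethenyl}‑4,4,5,5‑tetramethyl‑1,3,2‑dioxaborolane | CC(C)(C)[Si](C)(C)Oc1ccc(/C=C/B2OC(C)(C)C(C)(C)O2)cc1O[Si](C)(C)C(C)(C)C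
A1 | alternative 1 | (2R,3S,4R)‑2‑(4‑hydroxyphenyl)chromane‑3,4,7‑triol | Oc1ccc([C@H]2Oc3cc(O)ccc3[C@@H](O)[C@@H]2O)cc1
A2 | alternative 1 | piceatannol, (E)‑4‑[2‑(3,5‑dihydroxyphenyl)ethenyl]benzene‑1,2‑diol | Oc1cc(O)cc(/C=C/c2ccc(O)c(O)c2)c1
A3 | alternative 2 | 7‑methoxy‑2‑(4‑methoxyphenyl)‑4H‑chromen‑4‑one | COc1ccc(-c2cc(=O)c3ccc(OC)cc3o2)cc1
A4 | alternative 2 | 4‑(2‑bromo‑4,6‑dimethoxyphenyl)‑7‑methoxy‑2‑(4‑methoxyphenyl)chromenylium tetrafluoroborate | COc1ccc(-c2cc(-c3c(OC)cc(OC)cc3Br)c3ccc(OC)cc3[o+]2)cc1.F[B-](F)(F)F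
A5 | alternative 2 | (S)‑4‑(2‑bromo‑4,6‑dimethoxyphenyl)‑7‑methoxy‑2‑(4‑methoxyphenyl)‑4H‑chromene | COc1ccc(C2=C[C@H](c3c(OC)cc(OC)cc3Br)c3ccc(OC)cc3O2)cc1
A6 | alternative 3 | tert‑butyl{3‑[(R)‑{(2S,3R)‑3‑[2‑bromo‑4,6‑bis(tert‑butyldimethylsilyloxy)phenyl]oxiran‑2‑yl}[4‑(tert‑butyldimethylsilyloxy)phenyl]methoxy]phenoxy}dimethylsilane | CC(C)(C)[Si](C)(C)Oc1ccc(cc1)[C@@H](Oc1cccc(O[Si](C)(C)C(C)(C)C)c1)[C@H]1O[C@@H]1c1c(O[Si](C)(C)C(C)(C)C)cc(O[Si](C)(C)C(C)(C)C)cc1Br
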